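## Retrosynthetic overview

1. Target 11 ⇒ acyclic (14R)-β-bromo tertiary trifluoroacetate 9. The cyclohexane is formed last. The last step makes the only C–C bond of the synthesis (C10–C15) and the C11–OH by a bromonium/alkene/water cyclisation of a pre-set, enantiopure bromonium ion.
2. 9 ⇒ terminal alkene of 6, through the (14S)-epoxide 7 (reagent control) and SN2 opening by bromide. This sets C14, which then relays to C10 and C11.
3. 6 ⇒ tertiary alcohol 5 by 6-endo bromoetherification. The tetrahydropyran is formed first. C6 and C7 come from anti addition to the E-alkene, and the face is chosen by C3.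
4. 5 ⇒ (2R,3R)-epoxygeranylgeraniol 2 (asymmetric epoxidation, OH→Cl, invertive hydrolysis at C3) ⇒ geranylgeraniol 1.
5. Not used: the obvious cut through the C8–C9 tether with union of two preformed rings. The C20 chain is never cut, and there is no fragment coupling.

Assumption: carbon numbers follow geranylgeraniol (C1 = CH2Cl, C3 and C7 = ring C–O carbons, C15 = CMe2). The target is then 2S,3S,6R,7S,10R,11R,14R. The L-fructose-derived (ent-)Shi ketone is used as a purchased catalyst.

## Route

Step 1
Reactants: 1 (2E,6E,10E)-geranylgeraniol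
Product: 2 (2R,3R)-2,3-epoxygeranylgeraniol
Conditions: Ti(OiPr)4 (5 mol%), D-(−)-DET (6 mol%), t-BuOOH, 4 Å MS, CH2Cl2, −20 °C
Reagents that add atoms: tert-butyl hydroperoxide CC(C)(C)OO
Why: The Katsuki–Sharpless asymmetric epoxidation touches only the allylic-alcohol alkene of the four and, with D-(−)-tartrate, delivers oxygen to the face that gives the (2R,3R)-epoxide, which fixes C2 and the precursor of C3.

Step 2
Reactants: 2 (2R,3R)-2,3-epoxygeranylgeraniol
Product: 3 (2S,3R,6E,10E)-1-chloro-2,3-epoxy-3,7,11,15-tetramethylhexadeca-6,10,14-triene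
Conditions: PPh3, CCl4, solid NaHCO3, reflux
Reagents that add atoms: carbon tetrachloride ClC(Cl)(Cl)Cl
Why: The Appel chlorination replaces the primary OH by SN2 at C1 under neutral conditions, so the epoxide, both stereocentres (C2 is renamed S only because CH2Cl now outranks C3) and the three alkenes are untouched.

Step 3
Reactants: 3 (2S,3R,6E,10E)-1-chloro-2,3-epoxy-3,7,11,15-tetramethylhexadeca-6,10,14-triene
Product: 4 (2S,3S,6E,10E)-1-chloro-3,7,11,15-tetramethylhexadeca-6,10,14-triene-2,3-diol
Conditions: HClO4 (5 mol%), THF–H2O 4:1, 0 °C → rt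
Reagents that add atoms: water O
Why: In this acid-catalysed (A-2-like) epoxide hydrolysis water attacks the tertiary C3 from the rear with inversion, because charge builds up there and not at C2 next to CH2Cl, while the C2–O bond is kept, so the anti-diol (2S,3S) results.

Step 4
Reactants: 4 (2S,3S,6E,10E)-1-chloro-3,7,11,15-tetramethylhexadeca-6,10,14-triene-2,3-diol
Product: 5 (2S,3S,6E,10E)-1-chloro-2-(triethylsilyloxy)-3,7,11,15-tetramethylhexadeca-6,10,14-trien-3-ol
Conditions: TESCl (1.1 equiv), imidazole, CH2Cl2, 0 °C
Reagents that add atoms: chlorotriethylsilane CC[Si](Cl)(CC)CC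
Why: Chemoselective silyl ether formation takes the secondary C2–OH far faster than the hindered tertiary C3–OH, which removes the only competing O-nucleophile, shields the chlorohydrin from base and enlarges the C3 side chain for the next step.

Step 5
Reactants: 5 (2S,3S,6E,10E)-1-chloro-2-(triethylsilyloxy)-3,7,11,15-tetramethylhexadeca-6,10,14-trien-3-ol
Product: 6 (2S,3S,6R,7S,10E)-6-bromo-1-chloro-3,7-epoxy-2-(triethylsilyloxy)-3,7,11,15-tetramethylhexadeca-10,14-diene (tetrahydropyran; Br, C8 chain and C2 side chain equatorial; both ring methyls axial)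
Conditions: TBCO (1.05 equiv, slow addition), CH2Cl2–MeNO2 4:1, −30 °C, dark
Reagents that add atoms: 2,4,4,6-tetrabromocyclohexa-2,5-dienone (TBCO) O=C1C(Br)=CC(Br)(Br)C=C1Br
Why: In this 6-endo Markovnikov bromoetherification Br+ passes reversibly among the three alkenes but only the C6=C7 bromonium ion has an OH within reach, anti addition to the E-alkene fixes C6 relative to C7, and the chair transition state with Br, the C8 chain and the bulky C2 side chain equatorial (only Me/Me diaxial) selects the (6R,7S) face.

Step 6
Reactants: 6 (2S,3S,6R,7S,10E)-6-bromo-1-chloro-3,7-epoxy-2-(triethylsilyloxy)-3,7,11,15-tetramethylhexadeca-10,14-diene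
Product: 7 (14S)-14,15-epoxide of 6
Conditions: ent-Shi ketone (30 mol%), Oxone (1.0 equiv), K2CO3, Bu4NHSO4 (cat.), MeCN–DMM/aq. borate–EDTA buffer (pH 10.5), −5 °C, to about 65% conversion, 6 recycled
Reagents that add atoms: potassium peroxymonosulfate (active part of Oxone) [K+].[O-]S(=O)(=O)OO
Why: In the Shi asymmetric epoxidation the dioxirane of the L-fructose-derived ketone attacks the less hindered terminal isopropylidene alkene through the spiro transition state to give the (14S)-epoxide, and partial conversion keeps C10=C11 intact.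

Step 7
Reactants: 7 (14S)-14,15-epoxide of 6
Product: 8 (2S,3S,6R,7S,10E,14R)-6,14-dibromo-1-chloro-3,7-epoxy-2-(triethylsilyloxy)-3,7,11,15-tetramethylhexadec-10-en-15-ol
Conditions: Li2NiBr4 (0.4 M in THF, 1.5 equiv), THF, −20 → 0 °C; pH 7 buffer
Reagents that add atoms: dilithium tetrabromonickelate [Li+].[Li+].[Ni+2].[Br-].[Br-].[Br-].[Br-]
Why: In this SN2 epoxide opening (halohydrin formation) the soft bromide attacks the less substituted C14 with clean inversion, which gives the (14R) secondary bromide next to the tertiary alcohol.

Step 8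
Reactants: 8 (2S,3S,6R,7S,10E,14R)-6,14-dibromo-1-chloro-3,7-epoxy-2-(triethylsilyloxy)-3,7,11,15-tetramethylhexadec-10-en-15-ol
Product: 9 15-O-trifluoroacetate of 8
Conditions: (CF3CO)2O, pyridine, CH2Cl2, −20 °C; cold NaHCO3 wash, used at once
Reagents that add atoms: trifluoroacetic anhydride O=C(OC(=O)C(F)(F)F)C(F)(F)F
Why: O-acylation (esterification) of the only free OH turns it into a leaving group that can ionise under near-neutral conditions, without touching C14 or the acid-sensitive C10=C11 alkene.

Step 9
Reactants: 9 15-O-trifluoroacetate of 8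
Product: 11 CNP0182369.1 (2S,3S,6R,7S,10R,11R,14R), via TES ether of the target 10 (not isolated)
Conditions: HFIP, H2O (20 equiv), 0.01 M, 40 °C, 12 h; then aq. TFA (cat.), 0 °C, 1 h
Reagents that add atoms: water O
Why: Proposed new method: in strongly ionising, non-nucleophilic HFIP the tertiary trifluoroacetate leaves with anchimeric help from the anti C14–Br to give a configurationally defined bromonium ion, which the C10=C11 E-alkene opens at C15 through a chair transition state (Br and C9 chain equatorial, hence 10R) faster than Br+ can hop between alkenes, water then caps the C11 cation anti (equatorial OH, 11R) and the acid set free hydrolyses the TES ether, the closest known reaction type being the enantiospecific solvolytic bromonium polyene (cation–π) cyclisation of vicinal bromochlorides and activated bromohydrin esters.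

## Compound list

1 | (2E,6E,10E)-geranylgeraniol | OC/C=C(\C)CC/C=C(\C)CC/C=C(\C)CCC=C(C)C | starting material
2 | (2R,3R)-2,3-epoxygeranylgeraniol | OC[C@H]1O[C@]1(C)CC/C=C(\C)CC/C=C(\C)CCC=C(C)C | intermediate
3 | (2S,3R)-epoxy chloride | ClC[C@H]1O[C@]1(C)CC/C=C(\C)CC/C=C(\C)CCC=C(C)C | intermediate
4 | (2S,3S)-chlorodiol | O[C@](C)([C@H](O)CCl)CC/C=C(\C)CC/C=C(\C)CCC=C(C)C | intermediate
5 | (2S,3S)-2-O-TES chlorodiol | O[C@](C)([C@H](O[Si](CC)(CC)CC)CCl)CC/C=C(\C)CC/C=C(\C)CCC=C(C)C | intermediate
6 | (2S,3S,6R,7S)-bromotetrahydropyran diene | CC(C)=CCC/C(C)=C/CC[C@]1(C)O[C@](C)([C@H](O[Si](CC)(CC)CC)CCl)CC[C@H]1Br | intermediate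
7 | (14S)-14,15-epoxide | CC1(C)O[C@H]1CC/C(C)=C/CC[C@]1(C)O[C@](C)([C@H](O[Si](CC)(CC)CC)CCl)CC[C@H]1Br | intermediate
8 | (14R)-14-bromo-15-ol | CC(C)(O)[C@H](Br)CC/C(C)=C/CC[C@]1(C)O[C@](C)([C@H](O[Si](CC)(CC)CC)CCl)CC[C@H]1Br | intermediate
9 | (14R)-14-bromo-15-trifluoroacetate | CC(C)(OC(=O)C(F)(F)F)[C@H](Br)CC/C(C)=C/CC[C@]1(C)O[C@](C)([C@H](O[Si](CC)(CC)CC)CCl)CC[C@H]1Br | intermediate
10 | 2-O-TES ether of the target (not isolated) | CC1(C)[C@H](Br)CC[C@@](C)(O)[C@@H]1CC[C@]1(C)O[C@](C)([C@H](O[Si](CC)(CC)CC)CCl)CC[C@H]1Br | intermediate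
11 | CNP0182369.1 | CC1(C)[C@H](Br)CC[C@@](C)(O)[C@@H]1CC[C@]1(C)O[C@](C)([C@H](O)CCl)CC[C@H]1Br | target

## Step count and risks

Total step count: 9. Longest linear sequence: 9 (fully linear from 1). The two reagent-controlled steps (1 and 6) turn residual enantiomer into separable diastereomers, so chromatography of 11 gives the single enantiomer.

**Step 5 is the first of the three most likely failures.** It faces site selection among three alkenes, 6-endo against 5-exo closure, and facial control.

- The fallback sets out from 5 and comes back at 6. It makes the ring in two stages with a different bond order.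
- Compound 5 is cyclised under kinetic conditions (NBS, CH2Cl2, −78 °C), which favour O-attack at the less hindered C6. This gives the 2,5-trans-tetrahydrofuran carrying the tertiary C7 bromide, (2S,3S,6S,7R)-7-bromo-1-chloro-3,6-epoxy-2-(triethylsilyloxy)-3,7,11,15-tetramethylhexadeca-10,14-diene F1.
- F1 stems from the same bromonium face as 6.
- LiBr and catalytic ZnBr2 in CH2Cl2–HFIP then ionise the tertiary C–Br bond with participation of the ring oxygen (bicyclic oxonium ion). Bromide re-enters at C6 with inversion while oxygen stays on C7.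
- This rearrangement–ring expansion drains into the more stable six-membered secondary bromide 6.

**Step 7 is the second.** Bromide may open 7 at the tertiary carbon, or the epoxide may rearrange.

- The fallback sets out from 6 and comes back at 8, bypassing 7.
- NBS in THF–H2O at 0 °C forms the terminal bromohydrin directly. Markovnikov attack of water guarantees Br at C14 and OH at C15.
- C14 is then not controlled. Compound 8 is formed together with its epimer, the (14S)-14-bromo-15-ol F2, in about 1:1 ratio.
- The two are diastereomers because the head is enantiopure, and they are separated by preparative HPLC. Compound 8 goes on to step 8.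

**Step 9 is the third.** Water may re-capture the bromonium ion at C15, E1 loss of a proton may replace water capture at C11, and facial control at C11 may be weak.

- The fallback sets out from 9 and comes back at 10. It separates C–C bond formation from C–O bond formation.
- Compound 9 is solvolysed in dry HFIP with 2,6-di-tert-butyl-4-methylpyridine, so that the cyclisation ends by proton loss. This gives the endocyclic C11=C12 alkene F3 and the exocyclic C11 methylene alkene F4. C10 and C14 are set as in 10 and the TES group is kept.
- A Mukaiyama hydration (Mn(dpm)3, PhSiH3, O2, i-PrOH) sends both alkenes through the same tertiary C11 radical. Oxygen traps that radical on the equatorial side, away from the axial C15 methyl group, to give 10.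
- Aqueous TFA at 0 °C then frees 11.

## Further compounds

F1 | step 5 | (2S,3S,6S,7R)-7-bromo-1-chloro-3,6-epoxy-2-(triethylsilyloxy)-3,7,11,15-tetramethylhexadeca-10E,14-diene (2,5-trans-tetrahydrofuran, tertiary bromide) | CC(C)=CCC/C(C)=C/CC[C@@](C)(Br)[C@@H]1CC[C@](C)(O1)[C@H](O[Si](CC)(CC)CC)CCl
F2 | step 7 | (14S)-epimer of bromohydrin 8 | CC(C)(O)[C@@H](Br)CC/C(C)=C/CC[C@]1(C)O[C@](C)([C@H](O[Si](CC)(CC)CC)CCl)CC[C@H]1Br
F3 | step 9 | C11=C12 endocyclic alkene, 2-O-TES (C10–H and C14–Br placed as in 10) | CC1(C)[C@H](Br)CC=C(C)[C@@H]1CC[C@]1(C)O[C@](C)([C@H](O[Si](CC)(CC)CC)CCl)CC[C@H]1Br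
F4 | step 9 | C11 exocyclic methylene alkene, 2-O-TES (C10–H and C14–Br placed as in 10) | CC1(C)[C@H](Br)CCC(=C)[C@@H]1CC[C@]1(C)O[C@](C)([C@H](O[Si](CC)(CC)CC)CCl)CC[C@H]1Br
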